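**Remarks (assumptions on the chemistry)**
- Locants follow the tetralin numbering C1 (isopropyl), C2, C3, C4 (methyl), C4a, C5, C6, C7, C8, C8a, and O1', C2' (lactone carbonyl), C3' to C6' for the pyranone. Compound names use these locants even where lowest-locant rules would number differently.
- The target is drawn without a descriptor for the C8–C3' axis. It is assumed that rotamers about this bond equilibrate, and no step tries to control the axis.
- Methyl semisquarate 8 is assumed to form from dimethyl squarate in the same way as its well-known isopropyl homologue forms from diisopropyl squarate.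
- The given structures were checked and need no correction: (S)-carvone gives (1R,4S), and the kinetic Shapiro alkenyllithium puts the methyl-bearing carbon next to C4a as required.

## Structural features

Heimiomycin A is a 1,2,3,4-tetrahydronaphthalene in which a saturated ring A (C1–C4, C4a, C8a) is fused to a fully substituted benzene ring B (C4a, C5–C8, C8a). C8 of ring B is bonded to C3' of a 4-hydroxy-2-pyranone (ring C) that carries an (E)-4-hydroxystyryl group at C6'. The only stereocentres are C1 (isopropyl, R) and C4 (methyl, S); both are benzylic, they are trans, and they stand 1,4 across ring A and not side by side, which is the pattern of a p-menthane. Ring B carries a catechol at C5/C6, a formyl group at C7 and the pyranone at C8, so four different substituents sit on four neighbouring carbons with no symmetry to help. The fragile parts are the catechol next to the aldehyde (oxidation, base), the acidic enol of the pyranone and the (E)-styryl double bond (light, strong protic acid). The C8–C3' bond is flanked by the formyl group, the peri C1 with its isopropyl group, the lactone carbonyl and the enol oxygen, so joining the two ring systems is a hindered biaryl-type coupling. The stereocentres are therefore the easy part, and the real difficulty is the regiocontrolled hexasubstitution of ring B together with the crowded C8–C3' bond. The key step exploits the fact that C5, C6, C7 and C8, with oxygen on C5, C6 and (as a temporary handle) C8, are the four carbons of a methoxycyclobutenedione, while C4a=C8a is the double bond of a cyclohexenyl group from the p-menthane ketone; every ring B carbon thus receives its substituent by position before the ring exists.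

## Logic of the disconnections

**23 ⇒ 22.** The four O–CH3 bonds (at C5, C6, C4' and the styryl phenol) are cut last. The free catechol aldehyde and the acidic enol would interfere with every organometallic step, so they stay masked until the end. The gain is that all earlier intermediates are neutral ethers with a single kind of protecting group. The demand is one reagent that cleaves three aryl methyl ethers and one vinylogous methyl ester without harming the aldehyde or the styryl alkene.

**22 ⇒ 16 + 21.** The C8–C3' bond is cut. It is the only bond between two complete ring systems, and C8 carries an oxygen from the key step that can become a leaving group. The gain is convergence: a chiral tetralin half and an achiral pyranone half of similar size. The demand is a cross-coupling that tolerates ortho substituents on both partners and a free aldehyde.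

**21 ⇒ 20 ⇒ 18 + 19, and 18 ⇒ 17.** The C3'–Sn bond, the styryl C=C bond and the C3'–Br bond are cut in turn. C3' is the nucleophilic carbon of the vinylogous ester and the C6' methyl is vinylogously acidic, so both bonds form with the native polarity. The gain is that 21 reduces to two commercial compounds. The demand is that bromination precedes condensation, so that the electron-rich styrene never meets the electrophile, and that the condensation gives the E alkene.

**16 ⇒ 15 ⇒ 14.** The O–S bond and then the C7–CHO bond are cut. The C8 hydroxyl of 14 first directs the one-carbon electrophile to C7, its only free ortho position, and is then turned into the leaving group. The gain is that one oxygen serves twice and no separate halogenation is needed. The demand is that formylation comes before sulfonylation.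

**14 ⇒ 11 (key).** The C8–C8a bond is cut and ring B is traced back through 13 and 12 to a four-membered ring in which C5–C8 is already intact. A benzannulation in which each ring B carbon arrives with its substituent removes every regiochemical question on the arene. The gain is that an aromatic ring with four substituents becomes a cyclobutenone attached by one bond to ring A, with no new stereocentre. The demand is that the thermal opening turns the ring A alkene toward the ketene, and that the conditions leave C1 and C4 alone.

**11 ⇒ 5 + 8 (through 9 and 10).** The C4a–C5 bond and the O–CH3 bond on the C5 oxygen are cut. C4a is a natural alkenyl nucleophile and C5 a carbonyl carbon, so the polarity matches. The gain is the separation of chiral ring A from the four-carbon unit. The demand is threefold: an alkenyl metal with its double bond toward C8a and not toward C4, addition to the correct carbonyl of 8, and capping of a tertiary alkoxide so that the C5 and C8 oxygens emerge differentiated.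

**8 ⇒ 6 (through 7).** The C–H bond at the future C7 is traced back to a C–OCH3 bond. The target has no oxygen at C7, so one ester oxygen of 6 must be replaced by hydrogen. The gain is a symmetric commercial precursor. The demand is a single hydride addition followed by acid-induced transposition.

**5 ⇒ 3 + 4, and 3 ⇒ 1 (through 2).** The C=N bond is cut, then the C–H bonds made by hydrogenation. The hydrazone is the handle that turns the carbonyl carbon into the C4a nucleophile. The gain is that both stereocentres come from the chiral pool: C1 directly from 1, and C4 by equilibration against it. The demand is that hydrogenation is followed by epimerisation to the trans ketone and that the minor epimer is purged.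

## Other disconnections considered

**Alternative 1:** Gold furan–yne cycloisomerisation.
- Cut: C4a–C8a and C5–C6, which opens rings A and B together to the acyclic furan–alkyne A2 (a 2-substituted 3,4-bis(oxymethyl)furan whose side chain carries both stereocentres and ends in the alkyne).
- Forward key step: Ph3PAuNTf2 activates the alkyne, the furan attacks, and the cyclopropyl carbenoid, oxepine and arene oxide sequence gives phenol A1, with the furan oxygen becoming the C5 hydroxyl.
- In favour: two rings close in one catalytic step near room temperature without base or heat. On mildness and on rings closed per step this is better than the chosen plan. C7 and C8 already carry differentiated carbon substituents.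
- Against here:
  - A1 has no oxygen at C6, so the catechol still needs an ortho-hydroxylation.
  - C8 carries a CH2O carbon, which must be homologated and built into the whole pyranone at a crowded benzylic position.
  - C1 and C4 must be set by two separate asymmetric operations in an open chain, where carvone supplies both.
  - A six-membered carbocycle formed through an all-carbon tether with a branched furfurylic carbon is the less favourable case for this cycloisomerisation.
- Comparison: on structure the chosen plan maps all four ring B carbons at the right oxidation level, whereas A1 maps C5, C7 and C8 but needs C6 oxidation and C8 reconstruction. On mechanism both are atom-economic isomerisations, which is a tie. On step economy the alternative is expected to be longer, both before A2 and after A1.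

**Alternative 2:** Crossed union of an arylketene and an acylketene.
- Cut: C3'–C4' and O1'–C2' of the pyranone, giving aryl tert-butyl ynol ether A4 and styryl dioxinone A5.
- Forward key step: heating releases isobutene from A4 and acetone from A5; the arylketene and acylketene combine to the 4-hydroxypyranone A3.
- In favour:
  - The hindered C8–C3' bond is not made by an sp2–sp2 coupling, because C8 is joined to a linear alkyne carbon and the pyranone is grown on it.
  - The C4' hydroxyl emerges free, so no vinylogous methyl ester has to be cleaved.
  - Both points are better than the chosen plan, and both ketene precursors unmask without reagents.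
- Against here:
  - Two ketenes must react crosswise, in competition with dimerisation of each.
  - The unmasking temperatures must match, and the arylketene is doubly ortho-substituted.
  - A4 already contains all of ring B, so the harder half of the problem is untouched. A4 would be made from a C8 sulfonate such as 16 after acetal protection and alkynyl ether installation.
  - A3 still needs three O-methyl cleavages and acetal hydrolysis.
- Comparison: this is a complementary endgame and not a rival to the key step; it could replace steps 8–11 downstream of 16. Step count is about equal. The chosen plan keeps the bimolecular bond formation in a reaction class with predictable chemoselectivity; the alternative has the better answer to steric hindrance.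

**Alternative 3:** Dioxygenase oxidation of the bare tetralin.
- Cut: the C5–O and C6–O bonds, leading back to hydrocarbon A7.
- Forward key step: whole cells expressing a Rieske non-heme iron dioxygenase and its cis-dihydrodiol dehydrogenase convert A7 with O2 into catechol A6.
- In favour: no protecting groups on the catechol, oxygen as the oxidant, and a substrate class (tetralins) for which such enzyme systems exist. On redox and protecting-group economy this is better than the chosen plan.
- Against here:
  - Ring B of A7 is nearly symmetric, so the enzyme must choose C5/C6 over C7/C8 by telling a methyl-bearing from an isopropyl-bearing benzylic carbon.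
  - It must accept alkyl groups at both benzylic positions and avoid benzylic hydroxylation.
  - The catechol is toxic to cells and open to further ring cleavage.
  - After A6, C7 and especially C8 are plain C–H bonds with no handle for the pyranone, so halogenation, protection and the same hindered coupling still follow.
- Comparison: on structure the chosen key step differentiates all four ring B positions and leaves the C8 hydroxyl as a handle, whereas A6 solves only C5/C6. On mechanism the enzymatic step is milder, but its selectivity rests on an enzyme fit that cannot be argued from the substrate alone. Step economy is expected to be similar or worse once protection and C8 functionalisation are counted.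

Key step: step 5

## Route

Step 1
Reactants: 1 (S)-(+)-carvone, (5S)-2-methyl-5-(prop-1-en-2-yl)cyclohex-2-en-1-one
Product: 3 (2S,5S)-2-methyl-5-(propan-2-yl)cyclohexan-1-one (trans-tetrahydrocarvone), via C2-epimeric tetrahydrocarvone mixture 2 (not isolated)
Conditions: H2 (1 atm), Pd/C, MeOH, rt; filter; NaOMe (cat.), MeOH, rt
Reagents that add atoms: none
Why: Heterogeneous catalytic hydrogenation saturates the enone and isopropenyl double bonds without touching C5; base then equilibrates C2 through the enolate, and the trans diequatorial ketone should predominate (thermodynamic control of the new centre); residual cis epimer is expected to be removed when hydrazone 5 is crystallised.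

Step 2
Reactants: 3 (2S,5S)-2-methyl-5-(propan-2-yl)cyclohexan-1-one; 4 2,4,6-tri(propan-2-yl)benzenesulfonohydrazide
Product: 5 N'-[(1E,2S,5S)-2-methyl-5-(propan-2-yl)cyclohexylidene]-2,4,6-tri(propan-2-yl)benzenesulfonohydrazide
Conditions: MeOH, HCl (cat.), rt; crystallise
Reagents that add atoms: none
Why: Acid-catalysed hydrazone condensation; the E isomer, with the sulfonamide nitrogen on the CH2 side, avoids allylic strain with the C2 methyl and is also the geometry needed for deprotonation at that CH2 in step 4.

Step 3
Reactants: 6 dimethyl squarate, 3,4-dimethoxycyclobut-3-ene-1,2-dione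
Product: 8 3-methoxycyclobut-3-ene-1,2-dione (methyl semisquarate), via 4-hydroxy-2,3-dimethoxycyclobut-2-en-1-one 7 (not isolated)
Conditions: LiAlH(Ot-Bu)3, THF, −78 to −20 °C; aqueous work-up; conc. HCl (cat.), CH2Cl2, rt
Reagents that add atoms: none
Why: The bulky hydride adds once, 1,2, to a squarate carbonyl; acid then ionises the carbinol with allylic transposition and loss of methanol to give the semisquarate, the sequence established for dialkyl squarates; 8 is used promptly.

Step 4
Reactants: 5 trisylhydrazone; 8 3-methoxycyclobut-3-ene-1,2-dione
Product: 11 3,4-dimethoxy-4-[(3R,6S)-6-methyl-3-(propan-2-yl)cyclohex-1-en-1-yl]cyclobut-2-en-1-one (both C4 epimers), via alkenyllithium 9 (not isolated), via lithium alkoxide adduct 10 (not isolated)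
Conditions: n-BuLi (2.1 equiv), THF/TMEDA, −78 to 0 °C (N2 evolution); then 8, THF, −78 °C; then MeOTf (excess), −78 to 0 °C
Reagents that add atoms: methyl trifluoromethanesulfonate, COS(=O)(=O)C(F)(F)F
Why: Shapiro reaction: deprotonation of N–H and then of the less hindered α-CH2 syn to nitrogen, followed by loss of sulfinate and N2, gives the less substituted alkenyllithium 9 without touching C2–H; 9 adds 1,2 to the ketone-like carbonyl next to the methoxy-bearing carbon of 8 (the other carbonyl is a deactivated vinylogous ester), and methyl triflate caps the tertiary alkoxide; the new quaternary centre forms as a mixture that does not matter because step 5 destroys it.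

Step 5
Reactants: 11 3,4-dimethoxy-4-[(3R,6S)-6-methyl-3-(propan-2-yl)cyclohex-1-en-1-yl]cyclobut-2-en-1-one
Product: 14 (1R,4S)-5,6-dimethoxy-4-methyl-1-(propan-2-yl)-1,2,3,4-tetrahydronaphthalen-8-ol, via dienylketene 12 (not isolated), via cyclohexadienone 13 (not isolated)
Conditions: degassed toluene (dilute), 110 °C, N2
Reagents that add atoms: none
Why: On heating, the σ-bond between the methoxy-bearing sp3 carbon (future C5) and the carbonyl carbon (future C8) breaks in a thermal conrotatory 4π-electrocyclic opening to give dienylketene 12. Torquoselectivity is the selectivity the step needs: the π-donor methoxy group rotates outward, so the cyclohexenyl group turns inward and ends cis to the ketene across the new C5=C6 bond, while any inward-methoxy rotamer cannot close and can only revert. Ring B then closes by a thermal disrotatory 6π-electrocyclisation over the ketene C=C, C5=C6 and C4a=C8a bonds, which forms C8–C8a and gives cyclohexa-2,4-dienone 13. The only new sp3 centre, C8a in 13, is transient and is erased when 13 tautomerises to the phenol, so no permanent stereocentre is made and both epimers of 11 converge on 14. Regiochemistry is not decided here, because the order C5 (OMe), C6 (OMe), C7 (H), C8 (OH) was written into 11 by the carbonyl selectivity of step 4. The medium is neutral and free of base and radical sources, so the allylic C1–H and C4–H bonds are not engaged and the trans relationship is kept. The closest known reaction type is the thermal ring expansion of 4-alkenyl- and 4-aryl-4-alkoxycyclobutenones to hydroquinone monoethers.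

Step 6
Reactants: 14 (1R,4S)-5,6-dimethoxy-4-methyl-1-(propan-2-yl)-1,2,3,4-tetrahydronaphthalen-8-ol
Product: 15 (1R,4S)-8-hydroxy-5,6-dimethoxy-4-methyl-1-(propan-2-yl)-1,2,3,4-tetrahydronaphthalene-7-carbaldehyde
Conditions: MgCl2, Et3N, (CH2O)n, MeCN, reflux
Reagents that add atoms: paraformaldehyde (as formaldehyde), C=O
Why: Magnesium-mediated ortho-formylation (Casnati–Skattebøl type): the magnesium phenoxide delivers formaldehyde to C7, the only free ortho position, and a second equivalent of formaldehyde oxidises the benzylic alkoxide to the aldehyde.

Step 7
Reactants: 15 (1R,4S)-8-hydroxy-5,6-dimethoxy-4-methyl-1-(propan-2-yl)-1,2,3,4-tetrahydronaphthalene-7-carbaldehyde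
Product: 16 (1R,4S)-7-formyl-5,6-dimethoxy-4-methyl-1-(propan-2-yl)-1,2,3,4-tetrahydronaphthalen-8-yl trifluoromethanesulfonate
Conditions: Tf2O, pyridine, CH2Cl2, 0 °C
Reagents that add atoms: trifluoromethanesulfonic anhydride, O=S(=O)(OS(=O)(=O)C(F)(F)F)C(F)(F)F
Why: O-Sulfonylation of a phenol; the oxygen that directed the formylation becomes the leaving group at C8, and the ortho formyl group should make the C–O bond more reactive toward oxidative addition.

Step 8
Reactants: 17 4-methoxy-6-methyl-2H-pyran-2-one
Product: 18 3-bromo-4-methoxy-6-methyl-2H-pyran-2-one
Conditions: NBS, MeCN, rt, dark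
Reagents that add atoms: N-bromosuccinimide, O=C1CCC(=O)N1Br
Why: Electrophilic bromination at C3, the nucleophilic enol-ether carbon of the vinylogous ester, which is the normal halogenation site of 4-alkoxy-2-pyranones; done before the styryl group exists so that no electron-rich alkene competes.

Step 9
Reactants: 18 3-bromo-4-methoxy-6-methyl-2H-pyran-2-one; 19 4-methoxybenzaldehyde
Product: 20 3-bromo-4-methoxy-6-[(E)-2-(4-methoxyphenyl)ethenyl]-2H-pyran-2-one
Conditions: Mg(OMe)2, MeOH, reflux
Reagents that add atoms: none
Why: Vinylogous aldol condensation: the C6 methyl is deprotonated through the dienolate, adds to the aldehyde and dehydrates to the conjugated E alkene under thermodynamic control, as in the classical preparation of 6-styryl-4-methoxypyranones.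

Step 10
Reactants: 20 3-bromo-4-methoxy-6-[(E)-2-(4-methoxyphenyl)ethenyl]-2H-pyran-2-one
Product: 21 4-methoxy-6-[(E)-2-(4-methoxyphenyl)ethenyl]-3-(trimethylstannyl)-2H-pyran-2-one
Conditions: (Me3Sn)2, Pd(PPh3)4 (5 mol%), 1,4-dioxane, 100 °C, dark; chromatography on Et3N-deactivated silica
Reagents that add atoms: hexamethylditin, C[Sn](C)(C)[Sn](C)(C)C
Why: Palladium-catalysed stannylation of an sp2 bromide with a distannane (oxidative addition, Sn–Sn transmetalation, reductive elimination), known for 3-bromo-2-pyranones; the trimethylstannyl group is chosen for fast transmetalation in the hindered coupling that follows.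

Step 11
Reactants: 16 aryl triflate; 21 pyranonylstannane
Product: 22 (1R,4S)-5,6-dimethoxy-8-{4-methoxy-6-[(E)-2-(4-methoxyphenyl)ethenyl]-2-oxo-2H-pyran-3-yl}-4-methyl-1-(propan-2-yl)-1,2,3,4-tetrahydronaphthalene-7-carbaldehyde
Conditions: Pd(PPh3)4 (10 mol%), CuCl, LiCl, DMSO, 60 °C, dark
Reagents that add atoms: none
Why: Stille coupling of an aryl triflate with an alkenyl-type stannane; LiCl is needed for triflates and CuCl relays the pyranonyl group from tin through copper to palladium, the established remedy for congested partners; the ortho formyl group speeds oxidative addition and the two ortho groups on the pyranone side are single oxygen atoms.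

Step 12
Reactants: 22 tetra-O-methyl heimiomycin A
Product: 23 heimiomycin A, (1R,4S)-5,6-dihydroxy-8-{4-hydroxy-6-[(E)-2-(4-hydroxyphenyl)ethenyl]-2-oxo-2H-pyran-3-yl}-4-methyl-1-(propan-2-yl)-1,2,3,4-tetrahydronaphthalene-7-carbaldehyde
Conditions: BBr3 (excess), CH2Cl2, −78 °C to rt, dark; then MeOH, H2O; work-up under N2
Reagents that add atoms: none
Why: Lewis-acid ether cleavage: boron coordinates to each ether oxygen (helped by chelation to the aldehyde at C6–OMe and by the lactone carbonyl for the vinylogous ester) and bromide removes each methyl by SN2; aldehydes, stilbene-type alkenes and pyranones normally survive BBr3, and no stereocentre is involved.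

## Compound list

1 | (S)-(+)-carvone, (5S)-2-methyl-5-(prop-1-en-2-yl)cyclohex-2-en-1-one | CC1=CC[C@@H](CC1=O)C(C)=C | starting material
2 | (5S)-2-methyl-5-(propan-2-yl)cyclohexan-1-one, mixture of C2 epimers | CC(C)[C@H]1CCC(C)C(=O)C1 | intermediate (not isolated)
3 | (2S,5S)-2-methyl-5-(propan-2-yl)cyclohexan-1-one (trans) | CC(C)[C@H]1CC[C@H](C)C(=O)C1 | intermediate
4 | 2,4,6-tri(propan-2-yl)benzenesulfonohydrazide | CC(C)c1cc(C(C)C)c(S(=O)(=O)NN)c(C(C)C)c1 | starting material
5 | N'-[(1E,2S,5S)-2-methyl-5-(propan-2-yl)cyclohexylidene]-2,4,6-tri(propan-2-yl)benzenesulfonohydrazide | CC(C)[C@H]1CC[C@H](C)/C(=N/NS(=O)(=O)c2c(C(C)C)cc(C(C)C)cc2C(C)C)C1 | intermediate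
6 | dimethyl squarate, 3,4-dimethoxycyclobut-3-ene-1,2-dione | COC1=C(OC)C(=O)C1=O | starting material
7 | 4-hydroxy-2,3-dimethoxycyclobut-2-en-1-one (racemic) | COC1=C(OC)C(=O)C1O | intermediate (not isolated)
8 | 3-methoxycyclobut-3-ene-1,2-dione (methyl semisquarate) | COC1=CC(=O)C1=O | intermediate
9 | [(3R,6S)-6-methyl-3-(propan-2-yl)cyclohex-1-en-1-yl]lithium | CC(C)[C@H]1CC[C@H](C)C([Li])=C1 | intermediate (not isolated)
10 | lithium 2-methoxy-1-[(3R,6S)-6-methyl-3-(propan-2-yl)cyclohex-1-en-1-yl]-4-oxocyclobut-2-en-1-olate, both epimers at the carbinol carbon | CC(C)[C@H]1CC[C@H](C)C(=C1)C2(O[Li])C(OC)=CC2=O | intermediate (not isolated)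
11 | 3,4-dimethoxy-4-[(3R,6S)-6-methyl-3-(propan-2-yl)cyclohex-1-en-1-yl]cyclobut-2-en-1-one, both C4 epimers | CC(C)[C@H]1CC[C@H](C)C(=C1)C2(OC)C(OC)=CC2=O | intermediate (key-step precursor)
12 | (3Z)-3,4-dimethoxy-4-[(3R,6S)-6-methyl-3-(propan-2-yl)cyclohex-1-en-1-yl]buta-1,3-dien-1-one (dienylketene) | CC(C)[C@H]1CC[C@H](C)C(=C1)/C(OC)=C(\C=C=O)OC | intermediate (not isolated)
13 | (1R,4S)-5,6-dimethoxy-4-methyl-1-(propan-2-yl)-2,3,4,8a-tetrahydronaphthalen-8(1H)-one, C8a configuration unspecified | CC(C)[C@H]1CC[C@H](C)C2=C(OC)C(OC)=CC(=O)C12 | intermediate (not isolated)
14 | (1R,4S)-5,6-dimethoxy-4-methyl-1-(propan-2-yl)-1,2,3,4-tetrahydronaphthalen-8-ol | CC(C)[C@H]1CC[C@H](C)c2c(OC)c(OC)cc(O)c21 | intermediate (key-step product)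
15 | (1R,4S)-8-hydroxy-5,6-dimethoxy-4-methyl-1-(propan-2-yl)-1,2,3,4-tetrahydronaphthalene-7-carbaldehyde | CC(C)[C@H]1CC[C@H](C)c2c(OC)c(OC)c(C=O)c(O)c21 | intermediate
16 | (1R,4S)-7-formyl-5,6-dimethoxy-4-methyl-1-(propan-2-yl)-1,2,3,4-tetrahydronaphthalen-8-yl trifluoromethanesulfonate | CC(C)[C@H]1CC[C@H](C)c2c(OC)c(OC)c(C=O)c(OS(=O)(=O)C(F)(F)F)c21 | intermediate
17 | 4-methoxy-6-methyl-2H-pyran-2-one | Cc1cc(OC)cc(=O)o1 | starting material
18 | 3-bromo-4-methoxy-6-methyl-2H-pyran-2-one | Cc1cc(OC)c(Br)c(=O)o1 | intermediate
19 | 4-methoxybenzaldehyde | COc1ccc(C=O)cc1 | starting material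
20 | 3-bromo-4-methoxy-6-[(E)-2-(4-methoxyphenyl)ethenyl]-2H-pyran-2-one | COc1ccc(/C=C/c2cc(OC)c(Br)c(=O)o2)cc1 | intermediate
21 | 4-methoxy-6-[(E)-2-(4-methoxyphenyl)ethenyl]-3-(trimethylstannyl)-2H-pyran-2-one | COc1ccc(/C=C/c2cc(OC)c([Sn](C)(C)C)c(=O)o2)cc1 | intermediate
22 | (1R,4S)-5,6-dimethoxy-8-{4-methoxy-6-[(E)-2-(4-methoxyphenyl)ethenyl]-2-oxo-2H-pyran-3-yl}-4-methyl-1-(propan-2-yl)-1,2,3,4-tetrahydronaphthalene-7-carbaldehyde | CC(C)[C@H]1CC[C@H](C)c2c(OC)c(OC)c(C=O)c(-c3c(OC)cc(/C=C/c4ccc(OC)cc4)oc3=O)c21 | intermediate
23 | heimiomycin A | CC(C)[C@H]1CC[C@H](C)c2c(O)c(O)c(C=O)c(-c3c(O)cc(/C=C/c4ccc(O)cc4)oc3=O)c21 | target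

## Step count and least certain steps

Total step count: 12. Longest linear sequence: 8 steps from 1 (steps 1, 2, 4, 5, 6, 7, 11, 12).

**Step 5 (key step).** The most likely failure is bimolecular loss of the unhindered ketene 12 (dimerisation, O-acylation of phenol already formed) in competition with a closure that has to occur at a ring carbon next to the isopropyl-bearing C1. Any fraction that opens with methoxy inward adds to this, and the electron-rich monophenol may be oxidised on work-up. The fallback keeps the bond construction but changes the substrate and the point at which the two para oxygens are told apart. It sets out from 10 and comes back to the route at 15. Quenching 10 with aqueous NH4Cl in place of methyl triflate gives the carbinol 4-hydroxy-3-methoxy-4-[(3R,6S)-6-methyl-3-(propan-2-yl)cyclohex-1-en-1-yl]cyclobut-2-en-1-one F1. Heating F1 in toluene should give the hydroquinone (1R,4S)-6-methoxy-4-methyl-1-(propan-2-yl)-1,2,3,4-tetrahydronaphthalene-5,8-diol F2; the free hydroxyl is the parent substrate of this ring expansion and a strong outward-rotating group. F2 is kept under N2 and taken on crude. Formylation with MgCl2, Et3N and paraformaldehyde at C7, the only free position, gives (1R,4S)-5,8-dihydroxy-6-methoxy-4-methyl-1-(propan-2-yl)-1,2,3,4-tetrahydronaphthalene-7-carbaldehyde F3. In F3 the C8 hydroxyl is held in a hydrogen bond to the formyl group, so MeI and K2CO3 in acetone should methylate the free C5 hydroxyl first, giving 15.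

**Step 11 (Stille coupling).** The most likely failure is slow transmetalation at the doubly ortho-substituted C3' and slow reductive elimination to a four-fold ortho-substituted axis, which would let protodestannylation of 21 (C3' is an easily protonated enol-ether carbon) and homocoupling take over. The fallback reverses the polarity; it sets out from 16 and 20 and comes back at 22. Miyaura borylation of 16 (B2pin2, PdCl2(dppf), KOAc, dioxane, 90 °C) gives (1R,4S)-5,6-dimethoxy-4-methyl-1-(propan-2-yl)-8-(4,4,5,5-tetramethyl-1,3,2-dioxaborolan-2-yl)-1,2,3,4-tetrahydronaphthalene-7-carbaldehyde F4. Suzuki–Miyaura coupling of F4 with bromide 20 (Pd(OAc)2, SPhos, K3PO4, toluene/H2O, 90 °C), a catalyst system suited to hindered biaryls, gives 22 and needs no stannane.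

**Step 12 (global demethylation).** The most likely failure is incomplete cleavage of the vinylogous methyl ester at C4' under conditions mild enough for the styryl alkene. Under forcing conditions the risks are HBr-mediated damage to the electron-rich styrene and oxidation of the catechol during work-up. The fallback splits the deprotection into two operations with different mechanisms; it sets out from 22 and comes back at 23. Halide SN2 dealkylation with LiCl in DMF at 100–120 °C removes the methyl of the vinylogous ester, whose leaving group is carboxylate-like, and gives (1R,4S)-8-{4-hydroxy-6-[(E)-2-(4-methoxyphenyl)ethenyl]-2-oxo-2H-pyran-3-yl}-5,6-dimethoxy-4-methyl-1-(propan-2-yl)-1,2,3,4-tetrahydronaphthalene-7-carbaldehyde F5. The three remaining aryl methyl ethers are then cleaved with BBr3 in CH2Cl2 at −78 to 0 °C to give 23.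

**Step 4 (Shapiro, addition, methylation).** The most likely failure is premature protonation of 9 (by solvent or residual N–H species) and incomplete fragmentation, with the sulfinate by-product and excess base interfering with the addition to 8 and the capping of the hindered alkoxide. The fallback separates the making of the nucleophile from its use; it sets out from 5 and comes back at 11. The Shapiro reaction is run as before and 9 is quenched with I2 to give the isolable (3R,6S)-1-iodo-6-methyl-3-(propan-2-yl)cyclohex-1-ene F6, which is purified. Iodine–lithium exchange on F6 with t-BuLi (2 equiv) in Et2O at −78 °C regenerates 9 free of by-products; addition to 8 and methylation with MeOTf then give 11.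

## Further compounds

F1 | step 5 | 4-hydroxy-3-methoxy-4-[(3R,6S)-6-methyl-3-(propan-2-yl)cyclohex-1-en-1-yl]cyclobut-2-en-1-one (both C4 epimers) | CC(C)[C@H]1CC[C@H](C)C(=C1)C2(O)C(OC)=CC2=O
F2 | step 5 | (1R,4S)-6-methoxy-4-methyl-1-(propan-2-yl)-1,2,3,4-tetrahydronaphthalene-5,8-diol | CC(C)[C@H]1CC[C@H](C)c2c(O)c(OC)cc(O)c21
F3 | step 5 | (1R,4S)-5,8-dihydroxy-6-methoxy-4-methyl-1-(propan-2-yl)-1,2,3,4-tetrahydronaphthalene-7-carbaldehyde | CC(C)[C@H]1CC[C@H](C)c2c(O)c(OC)c(C=O)c(O)c21
F4 | step 11 | (1R,4S)-5,6-dimethoxy-4-methyl-1-(propan-2-yl)-8-(4,4,5,5-tetramethyl-1,3,2-dioxaborolan-2-yl)-1,2,3,4-tetrahydronaphthalene-7-carbaldehyde | CC(C)[C@H]1CC[C@H](C)c2c(OC)c(OC)c(C=O)c(B3OC(C)(C)C(C)(C)O3)c21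
F5 | step 12 | (1R,4S)-8-{4-hydroxy-6-[(E)-2-(4-methoxyphenyl)ethenyl]-2-oxo-2H-pyran-3-yl}-5,6-dimethoxy-4-methyl-1-(propan-2-yl)-1,2,3,4-tetrahydronaphthalene-7-carbaldehyde | CC(C)[C@H]1CC[C@H](C)c2c(OC)c(OC)c(C=O)c(-c3c(O)cc(/C=C/c4ccc(OC)cc4)oc3=O)c21
F6 | step 4 | (3R,6S)-1-iodo-6-methyl-3-(propan-2-yl)cyclohex-1-ene | CC(C)[C@H]1CC[C@H](C)C(I)=C1
A1 | alternative 1 | (1R,4S)-5-hydroxy trans-tetralin with C7 pivaloyloxymethyl and C8 tert-butyldimethylsilyloxymethyl (product of the gold cycloisomerisation) | CC(C)[C@H]1CC[C@H](C)c2c(O)cc(COC(=O)C(C)(C)C)c(CO[Si](C)(C)C(C)(C)C)c21
A2 | alternative 1 | furan–alkyne precursor: 2-[(3R,6S)-2,6-dimethyloct-7-yn-3-yl]furan with 3-(tert-butyldimethylsilyloxymethyl) and 4-(pivaloyloxymethyl) groups | CC(C)[C@@H](CC[C@H](C)C#C)c1occ(COC(=O)C(C)(C)C)c1CO[Si](C)(C)C(C)(C)C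
A3 | alternative 2 | tri-O-methyl heimiomycin A with C7 as dimethyl acetal (product of the ketene union) | CC(C)[C@H]1CC[C@H](C)c2c(OC)c(OC)c(C(OC)OC)c(-c3c(O)cc(/C=C/c4ccc(OC)cc4)oc3=O)c21
A4 | alternative 2 | (1R,4S)-8-(2-tert-butoxyethynyl)-7-(dimethoxymethyl)-5,6-dimethoxy-4-methyl-1-(propan-2-yl)-1,2,3,4-tetrahydronaphthalene | CC(C)[C@H]1CC[C@H](C)c2c(OC)c(OC)c(C(OC)OC)c(C#COC(C)(C)C)c21
A5 | alternative 2 | 6-[(E)-2-(4-methoxyphenyl)ethenyl]-2,2-dimethyl-4H-1,3-dioxin-4-one | CC1(C)OC(/C=C/c2ccc(OC)cc2)=CC(=O)O1
A6 | alternative 3 | (1R,4S)-4-methyl-1-(propan-2-yl)-1,2,3,4-tetrahydronaphthalene-5,6-diol (product of the enzymatic oxidation) | CC(C)[C@H]1CC[C@H](C)c2c(O)c(O)ccc21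
A7 | alternative 3 | (1R,4S)-4-methyl-1-(propan-2-yl)-1,2,3,4-tetrahydronaphthalene | CC(C)[C@H]1CC[C@H](C)c2ccccc21
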